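The dihydrofuran ring is cut at O1–C2 and C2–C3. Because C2 holds a single aryl substituent and is otherwise tied only to O1 and C3, it can be supplied as one benzylidene carbon that bridges the ends of the O1–C7a–C3a–C3 heterodiene once ring A is unmasked as an ortho-quinone methide. One base-mediated [4+1] annulation with a chiral thiolanium benzylide therefore closes the heterocycle, makes both bonds and sets the trans (2S,3R) centres. Its precursor is a racemic guaiacol-type phenol carrying an ortho CH(SO2Ph)CH2OTBS arm and a para 3-silyloxypropyl chain; the partner is a 3,5-dimethoxy-4-silyloxybenzyl (2S,5S)-2,5-dimethylthiolanium salt.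

Key step: step 10

Abbreviations: TBS = tert-butyldimethylsilyl; TIPS = triisopropylsilyl; Ms = methanesulfonyl.

Remark (assumption on the sense of induction): the methyl group cis to the benzylidene shields one ylide face. The precedent for this is ylide epoxidation, in which one enantiomer of the sulfide transfers benzylidene to benzaldehyde and delivers the (S,S)-epoxide. On the shielding model, with attack through the open face and inversion, the (2R,5R)-sulfide would give (2R,3S) in the annulation. The route therefore uses the (2S,5S)-sulfide, made with double inversion from (2R,5R)-hexane-2,5-diol, and assumes this facial preference holds with the methide acceptor.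

Remark (protecting groups): the syringyl hydroxyl is carried as a TIPS ether, so that one fluoride treatment ends the synthesis and no hydrogenolysis is run on a molecule with a benzylic C2–O1 bond.

Step 1
Reactants: 1 3-(4-hydroxy-3-methoxyphenyl)propan-1-ol
Product: 2 4-[3-(TBSO)propyl]-2-methoxyphenol
Conditions: TBSCl (1.05 equiv), imidazole (2.2 equiv), CH2Cl2, 0 °C
Reagents that add atoms: tert-butyldimethylsilyl chloride, CC(C)(C)[Si](C)(C)Cl
Why: Chemoselective silyl ether formation, in which the unhindered primary alcohol should react much faster than the hydrogen-bonded, ortho-substituted guaiacol hydroxyl, so that a limited amount of chloride at 0 °C leaves the phenol free.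

Step 2
Reactants: 2 4-[3-(TBSO)propyl]-2-methoxyphenol; 3 (tert-butyldimethylsilyloxy)acetaldehyde
Product: 5 rac-2-[1-hydroxy-2-(TBSO)ethyl]-6-methoxy-4-[3-(TBSO)propyl]phenol, via bromomagnesium phenolate 4 (not isolated)
Conditions: EtMgBr (1.0 equiv), Et2O, 0 °C; solvent switch to CH2Cl2; 3 (1.2 equiv), 0 °C to rt; aq NH4Cl
Reagents that add atoms: none
Why: Magnesium-phenolate-directed ortho-hydroxyalkylation (the aldehyde counterpart of magnesium-mediated ortho-formylation of phenols), in which the metal on the phenolate oxygen binds the aldehyde in a non-coordinating solvent and delivers it through a six-membered chelate to the only free ortho carbon; the new carbinol centre is racemic, which is harmless because it is planarised before the key step.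

Step 3
Reactants: 5 rac-2-[1-hydroxy-2-(TBSO)ethyl]-6-methoxy-4-[3-(TBSO)propyl]phenol
Product: 7 rac-2-[1-(phenylsulfonyl)-2-(TBSO)ethyl]-6-methoxy-4-[3-(TBSO)propyl]phenol, via ortho-hydroxybenzylic cation 6 (not isolated)
Conditions: freshly prepared PhSO2H (1.5 equiv), CH2Cl2, rt
Reagents that add atoms: benzenesulfinic acid, O=S(O)c1ccccc1
Why: Acid-promoted SN1-type substitution of an ortho-hydroxybenzylic alcohol, in which the sulfinic acid protonates the carbinol, water leaves to give cation 6 (stabilised by the ortho hydroxyl and held as an ion pair with benzenesulfinate) and the soft sulfinate collapses on the benzylic carbon through sulfur, which is the standard entry to 2-(1-sulfonylalkyl)phenols; the weak acid in an aprotic solvent should spare the primary TBS ethers, and the sulfone centre is racemic.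

Step 4
Reactants: 8 syringaldehyde (4-hydroxy-3,5-dimethoxybenzaldehyde)
Product: 9 3,5-dimethoxy-4-(TIPSO)benzaldehyde
Conditions: TIPSCl (1.2 equiv), imidazole (2.5 equiv), DMF, rt
Reagents that add atoms: triisopropylsilyl chloride, CC(C)[Si](Cl)(C(C)C)C(C)C
Why: Silylation of a phenol made more acidic by the para formyl group; the bulky TIPS ether, shielded further by the two flanking methoxy groups, is chosen to survive the carbonate base of step 10 and to fall to fluoride at the end.

Step 5
Reactants: 9 3,5-dimethoxy-4-(TIPSO)benzaldehyde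
Product: 10 [3,5-dimethoxy-4-(TIPSO)phenyl]methanol
Conditions: NaBH4, THF/EtOH, 0 °C
Reagents that add atoms: none
Why: Borohydride reduction of an aromatic aldehyde to the benzylic alcohol, conditions under which the hindered aryl silyl ether is stable.

Step 6
Reactants: 10 [3,5-dimethoxy-4-(TIPSO)phenyl]methanol
Product: 11 5-(bromomethyl)-1,3-dimethoxy-2-(TIPSO)benzene
Conditions: CBr4, PPh3, CH2Cl2, 0 °C
Reagents that add atoms: carbon tetrabromide, BrC(Br)(Br)Br
Why: Appel bromination of a primary benzylic alcohol under neutral conditions that leave the aryl silyl ether untouched; the reactive bromide is used directly after a short filtration.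

Step 7
Reactants: 12 (2R,5R)-hexane-2,5-diol
Product: 13 (2R,5R)-hexane-2,5-diyl dimethanesulfonate
Conditions: MsCl (2.4 equiv), Et3N (3 equiv), CH2Cl2, 0 °C
Reagents that add atoms: methanesulfonyl chloride, CS(=O)(=O)Cl
Why: Sulfonylation takes place at oxygen, so both stereogenic carbons keep their configuration.

Step 8
Reactants: 13 (2R,5R)-hexane-2,5-diyl dimethanesulfonate
Product: 14 (2S,5S)-2,5-dimethylthiolane
Conditions: Na2S·9H2O, DMSO, rt
Reagents that add atoms: Na2S (sodium sulfide), [Na+].[Na+].[S-2]
Why: Double SN2 displacement (intermolecular, then 5-exo-tet) inverts both carbons and should turn the (2R,5R)-dimesylate into the C2-symmetric (2S,5S)-thiolane, isolated by careful distillation because it is volatile.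

Step 9
Reactants: 11 5-(bromomethyl)-1,3-dimethoxy-2-(TIPSO)benzene; 14 (2S,5S)-2,5-dimethylthiolane
Product: 15 (2S,5S)-1-[3,5-dimethoxy-4-(TIPSO)benzyl]-2,5-dimethylthiolanium tetrafluoroborate
Conditions: AgBF4 (1.05 equiv), CH2Cl2, 0 °C to rt, dark
Reagents that add atoms: AgBF4 (silver tetrafluoroborate), [Ag+].F[B-](F)(F)F
Why: S-alkylation of a dialkyl sulfide by a benzylic bromide, made irreversible by precipitation of AgBr; the two lone pairs of the C2-symmetric sulfide are homotopic, so a single salt forms and sulfur is not a stereocentre.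

Step 10
Reactants: 7 rac-2-[1-(phenylsulfonyl)-2-(TBSO)ethyl]-6-methoxy-4-[3-(TBSO)propyl]phenol; 15 (2S,5S)-1-[3,5-dimethoxy-4-(TIPSO)benzyl]-2,5-dimethylthiolanium tetrafluoroborate
Product: 19 (2S,3R)-2-[3,5-dimethoxy-4-(TIPSO)phenyl]-7-methoxy-3-(TBSO-methyl)-5-[3-(TBSO)propyl]-2,3-dihydrobenzofuran, via ortho-quinone methide 16 (not isolated), via sulfonium benzylide 17 (not isolated), via betaine 18 (not isolated)
Conditions: 15 (1.5 equiv), Cs2CO3 (3.0 equiv), powdered 4 Å molecular sieves, dry MeCN, −20 °C; slow addition of 7; then 0 °C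
Reagents that add atoms: none
Why: Cs2CO3 deprotonates the phenol of 7, which expels benzenesulfinate (E1cB) to give the planar (E)-methide 16, and it also deprotonates salt 15 to the aryl-stabilised ylide 17. The ylide carbon adds in conjugate fashion to the exocyclic methide carbon (C2–C3 bond, ring A rearomatised) to give betaine 18, whose phenoxide then displaces the thiolane at the benzylic carbon (O1–C2 bond). The closest known reaction type is the base-mediated [4+1] annulation of sulfone-derived ortho-quinone methides with sulfonium ylides to trans-2,3-dihydrobenzofurans, combined with chiral-sulfide benzylidene transfer as used in asymmetric ylide epoxidation; a benzylic ylide in place of the usual carbonyl-stabilised one widens the scope without changing the mechanism. The dihydrofuran ring closes by 5-exo-tet SN2 displacement with inversion at C2. C2 is controlled by the thiolane, whose methyl group cis to the benzylidene blocks one ylide face, so that attack through the open face and inversion should give 2S with the (2S,5S)-sulfide; C3 is set in the same C–C bond formation, the anti approach that keeps the ylide aryl group away from ring A and the CH2OTBS arm leading to the trans (3R) product. The step needs capture of 16 before it tautomerises to the silyl enol ether or dimerises, which slow release of 16 at low temperature into an excess of 17 should secure; the racemic centre of 7 is of no consequence because it is planarised in 16.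

Step 11
Reactants: 19 (2S,3R)-2-[3,5-dimethoxy-4-(TIPSO)phenyl]-7-methoxy-3-(TBSO-methyl)-5-[3-(TBSO)propyl]-2,3-dihydrobenzofuran
Product: 20 (2S,3R)-2-(4-hydroxy-3,5-dimethoxyphenyl)-3-(hydroxymethyl)-5-(3-hydroxypropyl)-7-methoxy-2,3-dihydrobenzofuran
Conditions: Bu4NF (4 equiv), AcOH (4 equiv), THF, 0 °C to rt
Reagents that add atoms: none
Why: Fluoride-driven cleavage of the two primary TBS ethers and the aryl TIPS ether in one operation, buffered with acetic acid so that the freed para-phenol is not held as a phenoxide that could open the benzylic C2–O1 bond; neither stereocentre is touched.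

Compound list
1 | 3-(4-hydroxy-3-methoxyphenyl)propan-1-ol (dihydroconiferyl alcohol) | OCCCc1ccc(O)c(OC)c1 | starting material
2 | 4-[3-(tert-butyldimethylsilyloxy)propyl]-2-methoxyphenol | COc1cc(CCCO[Si](C)(C)C(C)(C)C)ccc1O | intermediate
3 | (tert-butyldimethylsilyloxy)acetaldehyde | O=CCO[Si](C)(C)C(C)(C)C | starting material
4 | bromomagnesium 4-[3-(tert-butyldimethylsilyloxy)propyl]-2-methoxyphenolate | COc1cc(CCCO[Si](C)(C)C(C)(C)C)ccc1O[Mg]Br | intermediate (not isolated)
5 | rac-2-[1-hydroxy-2-(tert-butyldimethylsilyloxy)ethyl]-6-methoxy-4-[3-(tert-butyldimethylsilyloxy)propyl]phenol | COc1cc(CCCO[Si](C)(C)C(C)(C)C)cc(C(O)CO[Si](C)(C)C(C)(C)C)c1O | intermediate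
6 | 1-[2-hydroxy-3-methoxy-5-[3-(tert-butyldimethylsilyloxy)propyl]phenyl]-2-(tert-butyldimethylsilyloxy)ethylium benzenesulfinate (ortho-hydroxybenzylic cation, ion pair) | COc1cc(CCCO[Si](C)(C)C(C)(C)C)cc([CH+]CO[Si](C)(C)C(C)(C)C)c1O.O=S([O-])c1ccccc1 | intermediate (not isolated)
7 | rac-2-[1-(phenylsulfonyl)-2-(tert-butyldimethylsilyloxy)ethyl]-6-methoxy-4-[3-(tert-butyldimethylsilyloxy)propyl]phenol | COc1cc(CCCO[Si](C)(C)C(C)(C)C)cc(C(CO[Si](C)(C)C(C)(C)C)S(=O)(=O)c2ccccc2)c1O | intermediate
8 | syringaldehyde (4-hydroxy-3,5-dimethoxybenzaldehyde) | COc1cc(C=O)cc(OC)c1O | starting material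
9 | 3,5-dimethoxy-4-(triisopropylsilyloxy)benzaldehyde | COc1cc(C=O)cc(OC)c1O[Si](C(C)C)(C(C)C)C(C)C | intermediate
10 | [3,5-dimethoxy-4-(triisopropylsilyloxy)phenyl]methanol | COc1cc(CO)cc(OC)c1O[Si](C(C)C)(C(C)C)C(C)C | intermediate
11 | 5-(bromomethyl)-1,3-dimethoxy-2-(triisopropylsilyloxy)benzene | COc1cc(CBr)cc(OC)c1O[Si](C(C)C)(C(C)C)C(C)C | intermediate
12 | (2R,5R)-hexane-2,5-diol | C[C@@H](O)CC[C@@H](C)O | starting material
13 | (2R,5R)-hexane-2,5-diyl dimethanesulfonate | C[C@@H](OS(C)(=O)=O)CC[C@@H](C)OS(C)(=O)=O | intermediate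
14 | (2S,5S)-2,5-dimethylthiolane | C[C@H]1CC[C@H](C)S1 | intermediate
15 | (2S,5S)-1-[3,5-dimethoxy-4-(triisopropylsilyloxy)benzyl]-2,5-dimethylthiolanium tetrafluoroborate | C[C@H]1CC[C@H](C)[S+]1Cc1cc(OC)c(O[Si](C(C)C)(C(C)C)C(C)C)c(OC)c1.F[B-](F)(F)F | intermediate
16 | (E)-6-[2-(tert-butyldimethylsilyloxy)ethylidene]-2-methoxy-4-[3-(tert-butyldimethylsilyloxy)propyl]cyclohexa-2,4-dien-1-one (ortho-quinone methide) | O=C1C(OC)=CC(CCCO[Si](C)(C)C(C)(C)C)=C/C1=C\CO[Si](C)(C)C(C)(C)C | intermediate (not isolated)
17 | (2S,5S)-2,5-dimethylthiolanium [3,5-dimethoxy-4-(triisopropylsilyloxy)phenyl]methylide (sulfonium benzylide) | C[C@H]1CC[C@H](C)[S+]1[CH-]c1cc(OC)c(O[Si](C(C)C)(C(C)C)C(C)C)c(OC)c1 | intermediate (not isolated)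
18 | betaine: 2-methoxy-4-[3-(TBSO)propyl]-6-[(1R,2R)-3-(TBSO)-1-[3,5-dimethoxy-4-(TIPSO)phenyl]-1-[(2S,5S)-2,5-dimethylthiolan-1-ium-1-yl]propan-2-yl]phenolate | [O-]c1c(OC)cc(CCCO[Si](C)(C)C(C)(C)C)cc1[C@H](CO[Si](C)(C)C(C)(C)C)[C@H](c1cc(OC)c(O[Si](C(C)C)(C(C)C)C(C)C)c(OC)c1)[S+]1[C@@H](C)CC[C@@H]1C | intermediate (not isolated)
19 | (2S,3R)-2-[3,5-dimethoxy-4-(triisopropylsilyloxy)phenyl]-7-methoxy-3-[(tert-butyldimethylsilyloxy)methyl]-5-[3-(tert-butyldimethylsilyloxy)propyl]-2,3-dihydrobenzofuran (trans) | COc1cc([C@H]2Oc3c(OC)cc(CCCO[Si](C)(C)C(C)(C)C)cc3[C@@H]2CO[Si](C)(C)C(C)(C)C)cc(OC)c1O[Si](C(C)C)(C(C)C)C(C)C | intermediate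
20 | (2S,3R)-2-(4-hydroxy-3,5-dimethoxyphenyl)-3-(hydroxymethyl)-5-(3-hydroxypropyl)-7-methoxy-2,3-dihydrobenzofuran (CNP0188630.1) | COc1cc([C@H]2Oc3c(OC)cc(CCCO)cc3[C@@H]2CO)cc(OC)c1O | target

Total step count: 11.
Longest linear sequence: 6 steps (8 → 9 → 10 → 11 → 15 → 19 → 20; steps 4, 5, 6, 9, 10, 11).

Steps most likely to fail

1. Step 10. What may go wrong: the thiolane may discriminate the ylide faces poorly on a methide acceptor, or the anti approach may not dominate, so that the product does not form as a single stereoisomer. Fallback (stereocontrol by separation instead of by reagent), setting out from 11 and 7: bromide 11 alkylates tetrahydrothiophene (AgBF4, CH2Cl2) to give achiral 1-[3,5-dimethoxy-4-(triisopropylsilyloxy)benzyl]thiolanium tetrafluoroborate F1. Its ylide (Cs2CO3, MeCN) with sulfone 7 should give the racemic trans annulation product F2, which is resolved by preparative supercritical-fluid chromatography on a chiral stationary phase. The (2S,3R) fraction is 19, where the route is rejoined.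

2. Step 2. What may go wrong: the magnesium alkoxide of the product may ionise onward to the methide and be captured by a second phenolate, or the enolisable aldehyde may self-condense before C–C bond formation. Fallback (formylation and one-carbon homologation), setting out from 2: ortho-formylation (MgCl2, Et3N, paraformaldehyde, MeCN, reflux) gives 2-hydroxy-3-methoxy-5-[3-(tert-butyldimethylsilyloxy)propyl]benzaldehyde F3. Addition of (iPrO)Me2SiCH2MgCl (2.5 equiv, THF, 0 °C) gives rac-2-[1-hydroxy-2-(isopropoxydimethylsilyl)ethyl]-6-methoxy-4-[3-(tert-butyldimethylsilyloxy)propyl]phenol F4. Tamao oxidation (H2O2, KF, KHCO3, THF/MeOH) gives rac-1-[2-hydroxy-3-methoxy-5-[3-(tert-butyldimethylsilyloxy)propyl]phenyl]ethane-1,2-diol F5. Silylation of its primary hydroxyl (TBSCl 1.05 equiv, Et3N, catalytic 4-dimethylaminopyridine, CH2Cl2, 0 °C) returns to 5.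

3. Step 3. What may go wrong: ionisation of a carbinol with an electron-withdrawing β-silyloxy group may be slow, and forcing the acid may cause silyl loss or a 1,2-hydride shift to the arylacetaldehyde. Fallback (sulfur introduced at the sulfide level under neutral conditions, then oxidised), setting out from 5: Mitsunobu thioetherification (PhSH, PPh3, diisopropyl azodicarboxylate, THF, 0 °C) gives rac-2-[1-(phenylthio)-2-(tert-butyldimethylsilyloxy)ethyl]-6-methoxy-4-[3-(tert-butyldimethylsilyloxy)propyl]phenol F6. Oxidation with H2O2 and catalytic (NH4)6Mo7O24 in EtOH (0 °C to rt) returns to sulfone 7.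

Further compounds
F1 | step 10 | 1-[3,5-dimethoxy-4-(triisopropylsilyloxy)benzyl]thiolanium tetrafluoroborate | C1CC[S+](C1)Cc1cc(OC)c(O[Si](C(C)C)(C(C)C)C(C)C)c(OC)c1.F[B-](F)(F)F
F2 | step 10 | racemic trans annulation product (equimolar mixture of 19 and its enantiomer) | COc1cc([C@H]2Oc3c(OC)cc(CCCO[Si](C)(C)C(C)(C)C)cc3[C@@H]2CO[Si](C)(C)C(C)(C)C)cc(OC)c1O[Si](C(C)C)(C(C)C)C(C)C.COc1cc([C@@H]2Oc3c(OC)cc(CCCO[Si](C)(C)C(C)(C)C)cc3[C@H]2CO[Si](C)(C)C(C)(C)C)cc(OC)c1O[Si](C(C)C)(C(C)C)C(C)C
F3 | step 2 | 2-hydroxy-3-methoxy-5-[3-(tert-butyldimethylsilyloxy)propyl]benzaldehyde | COc1cc(CCCO[Si](C)(C)C(C)(C)C)cc(C=O)c1O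
F4 | step 2 | rac-2-[1-hydroxy-2-(isopropoxydimethylsilyl)ethyl]-6-methoxy-4-[3-(tert-butyldimethylsilyloxy)propyl]phenol | COc1cc(CCCO[Si](C)(C)C(C)(C)C)cc(C(O)C[Si](C)(C)OC(C)C)c1O
F5 | step 2 | rac-1-[2-hydroxy-3-methoxy-5-[3-(tert-butyldimethylsilyloxy)propyl]phenyl]ethane-1,2-diol | COc1cc(CCCO[Si](C)(C)C(C)(C)C)cc(C(O)CO)c1O
F6 | step 3 | rac-2-[1-(phenylthio)-2-(tert-butyldimethylsilyloxy)ethyl]-6-methoxy-4-[3-(tert-butyldimethylsilyloxy)propyl]phenol | COc1cc(CCCO[Si](C)(C)C(C)(C)C)cc(C(CO[Si](C)(C)C(C)(C)C)Sc2ccccc2)c1O
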